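TBS = tert-butyldimethylsilyl; TBSO = tert-butyldimethylsilyloxy. Heptanoid numbering is used for the chain (C1 to C7); the target is (3R,7S).

**Retrosynthetic overview**
1. Chalcone C=C: Claisen–Schmidt condensation of a 3′-alkylated 2′,4′-dihydroxy-6′-methoxyacetophenone with benzaldehyde; the same hydroxide removes the two aryl silyl ethers and the C3 acetate.
2. C6–C7 bond: enantioselective addition of an (E)-alkenylboronate to an ortho-quinone methide under a chiral biphenol catalyst; this sets C7.
3. Quinone methide precursor: a benzhydrol from an aryltitanium reagent and 3-acetyl-2,6-dihydroxy-4-methoxybenzaldehyde, itself made by C3-formylation of the commercial acetophenone (this fixes the ring substitution pattern).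
4. Alkenylboronate: hydroboration of a (3R)-homopropargylic acetate, from asymmetric propargylation (sets C3) of a 3-arylpropanal made by a Heck reaction.
5. Rings: no ring is built; the three benzene rings are bought and joined in the order C1 aryl, then the two C7 aryls, then the chalcone phenyl.

Assumption: the catalyst antipodes in steps 2 and 7 are assigned from the accepted transition-state models for these reaction classes; if the first product shows the opposite sense, the mirror-image catalyst (also commercial) is used and nothing else changes.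

**Route**

Step 1
Reactants: 1 tert-butyl(4-iodophenoxy)dimethylsilane
Product: 2 3-[4-(TBSO)phenyl]propanal
Conditions: allyl alcohol, Pd(OAc)2 (3 mol %), Bu4NCl, NaHCO3, DMF, 40 °C
Reagents that add atoms: allyl alcohol, C=CCO
Why: Jeffery-type Heck arylation puts the aryl group on the terminal alkene carbon, and β-hydride elimination toward the carbinol gives an enol that tautomerises to the saturated aldehyde; no stereocenter is formed.

Step 2
Reactants: 2 3-[4-(TBSO)phenyl]propanal
Product: 3 (3R)-1-[4-(TBSO)phenyl]hex-5-yn-3-ol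
Conditions: allenylboronic acid pinacol ester, (S)-3,3′-bis(2,4,6-triisopropylphenyl)-1,1′-binaphthalene-2,2′-diyl hydrogen phosphate (5 mol %), 4 Å MS, toluene, 0 °C; aqueous work-up
Reagents that add atoms: allenylboronic acid pinacol ester, C=C=CB1OC(C)(C)C(C)(C)O1
Why: Chiral phosphoric acid-catalysed asymmetric propargylation (allenylboration) runs through a closed six-membered SE2′ transition state in which the acid binds the boronate oxygen and the formyl hydrogen, so the allenyl terminus is delivered to the Si face of the aldehyde and the (3R) carbinol is set.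

Step 3
Reactants: 3 (3R)-1-[4-(TBSO)phenyl]hex-5-yn-3-ol
Product: 4 (3R)-1-[4-(TBSO)phenyl]hex-5-yn-3-yl acetate
Conditions: Ac2O, Et3N, 4-(dimethylamino)pyridine (cat.), CH2Cl2, 0 °C to rt
Reagents that add atoms: acetic anhydride, CC(=O)OC(C)=O
Why: Nucleophile-catalysed acylation masks the alcohol, with retention at C3, as an ester that tolerates hydroboration and boronate exchange and is removed by the hydroxide of the last step.

Step 4
Reactants: 4 (3R)-1-[4-(TBSO)phenyl]hex-5-yn-3-yl acetate
Product: 6 dicyclohexyl [(1E,4R)-4-acetoxy-6-[4-(TBSO)phenyl]hex-1-en-1-yl]boronate, via alkenyldicyclohexylborane 5 (not isolated)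
Conditions: BH3·SMe2, cyclohexene (2 equiv), THF, 0 °C (gives Cy2BH); then 4, 0 °C to rt; then anhydrous Me3NO (2 equiv), 0 °C to rt; volatiles removed under vacuum, used crude
Reagents that add atoms: borane–dimethyl sulfide, [BH3-][S+](C)C; cyclohexene, C1=CCCCC1; trimethylamine N-oxide, C[N+](C)(C)[O-]
Why: Brown hydroboration with a bulky dialkylborane is syn and anti-Markovnikov and gives only the (E)-1-alkenylborane, and the amine oxide then oxidises the two secondary alkyl–boron bonds in preference to the alkenyl–boron bond, leaving an exchange-labile dialkyl boronate.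

Step 5
Reactants: 7 1-(2,4-dihydroxy-6-methoxyphenyl)ethan-1-one
Product: 8 3-acetyl-2,6-dihydroxy-4-methoxybenzaldehyde
Conditions: POCl3 (1.2 equiv), DMF, EtOAc, 0 °C to rt; then H2O, 50 °C
Reagents that add atoms: N,N-dimethylformamide, CN(C)C=O; water, O
Why: Vilsmeier–Haack formylation attacks C3, the position flanked by both hydroxyls and para to the methoxy group (the site formylated in orsellinates and acylphloroglucinols), and at or below room temperature ring substitution outruns reaction at the acetyl methyl group.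

Step 6
Reactants: 8 3-acetyl-2,6-dihydroxy-4-methoxybenzaldehyde; 9 (4-bromophenoxy)(tert-butyl)dimethylsilane
Product: 12 1-[2,4-dihydroxy-3-[hydroxy[4-(TBSO)phenyl]methyl]-6-methoxyphenyl]ethan-1-one (racemic), via arylmagnesium bromide 10 (not isolated), via aryltitanium triisopropoxide 11 (not isolated)
Conditions: 9 (3.3 equiv), Mg, THF, rt; ClTi(OiPr)3 (3.3 equiv), −78 °C; then 8, −40 to 0 °C; cold aq. NH4Cl; used without delay
Reagents that add atoms: none
Why: Chemoselective 1,2-addition of an aryltitanium reagent (Grignard formation, then transmetalation) takes the aldehyde and leaves the hindered, chelated acetyl group alone, since aryltitanium triisopropoxides add to aldehydes but not to ketones; the new carbinol center is racemic and is erased in step 7.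

Step 7
Reactants: 12 1-[2,4-dihydroxy-3-[hydroxy[4-(TBSO)phenyl]methyl]-6-methoxyphenyl]ethan-1-one; 6 dicyclohexyl [(1E,4R)-4-acetoxy-6-[4-(TBSO)phenyl]hex-1-en-1-yl]boronate
Product: 14 (3R,5E,7S)-7-(3-acetyl-2,6-dihydroxy-4-methoxyphenyl)-1,7-bis[4-(TBSO)phenyl]hept-5-en-3-yl acetate, via ortho-quinone methide 13 (not isolated)
Conditions: 6 (1.5 equiv), (R)-3,3′-dibromo-1,1′-bi-2-naphthol (15 mol %), 4 Å MS, PhCF3, 40 °C
Reagents that add atoms: none
Why: Biphenol-catalysed enantioselective conjugate alkenylation of an ortho-quinone methide: 12 loses water on boron to give 13, and the binaphthol-bound alkenylboronate coordinates the quinone-methide oxygen and transfers the alkenyl group through a closed chair transition state to one face of the exocyclic carbon, which sets (7S) with retention of the E alkene while C3 is untouched.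

Step 8
Reactants: 14 (3R,5E,7S)-7-(3-acetyl-2,6-dihydroxy-4-methoxyphenyl)-1,7-bis[4-(TBSO)phenyl]hept-5-en-3-yl acetate; 15 benzaldehyde
Product: 16 target
Conditions: 15 (3 equiv), KOH (50% aq., excess), EtOH, 0 °C to rt; then cold dilute HCl to pH 5
Reagents that add atoms: none
Why: Claisen–Schmidt aldol condensation gives the thermodynamic (E)-enone while the hydroxide also cleaves the two aryl silyl ethers and the acetate; the strongly basic medium holds the chalcone as its open phenolate, and neither stereocenter is epimerisable under these conditions.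

**Compound list**
1 | tert-butyl(4-iodophenoxy)dimethylsilane | CC(C)(C)[Si](C)(C)Oc1ccc(I)cc1 | starting material
2 | 3-[4-(TBSO)phenyl]propanal | CC(C)(C)[Si](C)(C)Oc1ccc(CCC=O)cc1 | intermediate
3 | (3R)-1-[4-(TBSO)phenyl]hex-5-yn-3-ol | C#CC[C@H](O)CCc1ccc(O[Si](C)(C)C(C)(C)C)cc1 | intermediate
4 | (3R)-1-[4-(TBSO)phenyl]hex-5-yn-3-yl acetate | C#CC[C@H](OC(C)=O)CCc1ccc(O[Si](C)(C)C(C)(C)C)cc1 | intermediate
5 | [(1E,4R)-4-acetoxy-6-[4-(TBSO)phenyl]hex-1-en-1-yl]dicyclohexylborane | C1CCCCC1B(C1CCCCC1)/C=C/C[C@H](OC(C)=O)CCc1ccc(O[Si](C)(C)C(C)(C)C)cc1 | intermediate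
6 | dicyclohexyl [(1E,4R)-4-acetoxy-6-[4-(TBSO)phenyl]hex-1-en-1-yl]boronate | C1CCCCC1OB(OC1CCCCC1)/C=C/C[C@H](OC(C)=O)CCc1ccc(O[Si](C)(C)C(C)(C)C)cc1 | intermediate
7 | 1-(2,4-dihydroxy-6-methoxyphenyl)ethan-1-one (2′,4′-dihydroxy-6′-methoxyacetophenone) | COc1cc(O)cc(O)c1C(C)=O | starting material
8 | 3-acetyl-2,6-dihydroxy-4-methoxybenzaldehyde | COc1cc(O)c(C=O)c(O)c1C(C)=O | intermediate
9 | (4-bromophenoxy)(tert-butyl)dimethylsilane | CC(C)(C)[Si](C)(C)Oc1ccc(Br)cc1 | starting material
10 | [4-(TBSO)phenyl]magnesium bromide | CC(C)(C)[Si](C)(C)Oc1ccc([Mg]Br)cc1 | intermediate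
11 | tri(propan-2-yloxy)[4-(TBSO)phenyl]titanium | CC(C)O[Ti](OC(C)C)(OC(C)C)c1ccc(O[Si](C)(C)C(C)(C)C)cc1 | intermediate
12 | 1-[2,4-dihydroxy-3-[hydroxy[4-(TBSO)phenyl]methyl]-6-methoxyphenyl]ethan-1-one (racemic) | COc1cc(O)c(C(O)c2ccc(O[Si](C)(C)C(C)(C)C)cc2)c(O)c1C(C)=O | intermediate
13 | 4-acetyl-5-hydroxy-3-methoxy-6-[[4-(TBSO)phenyl]methylidene]cyclohexa-2,4-dien-1-one (exocyclic alkene geometry not defined) | COC1=CC(=O)C(=Cc2ccc(O[Si](C)(C)C(C)(C)C)cc2)C(O)=C1C(C)=O | intermediate
14 | (3R,5E,7S)-7-(3-acetyl-2,6-dihydroxy-4-methoxyphenyl)-1,7-bis[4-(TBSO)phenyl]hept-5-en-3-yl acetate | COc1cc(O)c([C@@H](/C=C/C[C@H](OC(C)=O)CCc2ccc(O[Si](C)(C)C(C)(C)C)cc2)c2ccc(O[Si](C)(C)C(C)(C)C)cc2)c(O)c1C(C)=O | intermediate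
15 | benzaldehyde | O=Cc1ccccc1 | starting material
16 | (E)-1-[2,4-dihydroxy-3-[(1S,2E,5R)-5-hydroxy-1,7-bis(4-hydroxyphenyl)hept-2-en-1-yl]-6-methoxyphenyl]-3-phenylprop-2-en-1-one | COc1cc(O)c([C@@H](/C=C/C[C@H](O)CCc2ccc(O)cc2)c2ccc(O)cc2)c(O)c1C(=O)/C=C/c1ccccc1 | target

**Step count and risks**
Total steps: 8. Longest linear sequence: 6 steps (steps 1, 2, 3, 4, 7, 8); the second branch (steps 5 and 6) joins at step 7.

The three steps most likely to fail are 7, 6 and 8.

Step 7 is the key step and has no close precedent on a substrate that carries a chelating ortho-hydroxyacetophenone, a second free phenol and a large, crude, functionalised boronate; conversion or selectivity may be poor. The fallback sets out from 12 and 4 and comes back at 14. The same biphenol-catalysed addition is run on 12 with commercial dibutyl vinylboronate, the smallest and cleanest alkenylboronate, to give 1-[2,4-dihydroxy-6-methoxy-3-[(1S)-1-[4-(TBSO)phenyl]prop-2-en-1-yl]phenyl]ethan-1-one F1. Alkyne 4 is semihydrogenated (H2, Pd/CaCO3 poisoned with Pb(OAc)2, quinoline, EtOAc) to (3R)-1-[4-(TBSO)phenyl]hex-5-en-3-yl acetate F2. F1 and F2 (in excess) are then joined by olefin cross-metathesis (second-generation Grubbs catalyst, CH2Cl2, 40 °C), which forms the C5=C6 bond E-selectively and gives 14.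

Step 6 may fail through attack or enolisation at the acetyl group, sluggish addition to the doubly phenoxide-flanked aldehyde, or loss of the labile benzhydrol on work-up. The fallback sets out from 8 and comes back at 14, and replaces the organometallic addition by a Petasis borono-Mannich reaction, which tolerates the ketone and the free phenols. Compound 8, morpholine and [4-(TBSO)phenyl]boronic acid (EtOH, 40 °C) give 1-[2,4-dihydroxy-6-methoxy-3-[morpholin-4-yl[4-(TBSO)phenyl]methyl]phenyl]ethan-1-one F3. Warming F3 in EtOH with AcOH exchanges the amine through the quinone methide to give 1-[3-[ethoxy[4-(TBSO)phenyl]methyl]-2,4-dihydroxy-6-methoxyphenyl]ethan-1-one F4. F4 is a stable quinone methide precursor and is used with 6 under the conditions of step 7 in place of 12 to give 14.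

Step 8 may stall because the 4′-phenoxide, together with three further phenoxides, deactivates the methyl ketone toward enolisation, and the chalcone can close to the flavanone on acidification. The fallback sets out from 14 and comes back at 16. The free 4′-hydroxyl (the 2′-hydroxyl is chelated and stays) is capped with chloromethyl methyl ether and i-Pr2NEt in CH2Cl2 to give (3R,5E,7S)-7-[3-acetyl-2-hydroxy-4-methoxy-6-(methoxymethoxy)phenyl]-1,7-bis[4-(TBSO)phenyl]hept-5-en-3-yl acetate F5. The Claisen–Schmidt condensation of F5 with 15 (KOH, EtOH), now on a mono-phenoxide ketone, gives (E)-1-[2-hydroxy-3-[(1S,2E,5R)-5-hydroxy-1,7-bis(4-hydroxyphenyl)hept-2-en-1-yl]-6-methoxy-4-(methoxymethoxy)phenyl]-3-phenylprop-2-en-1-one F6. Brief treatment of F6 with dilute HCl in MeOH at 40 °C removes the acetal and gives 16; the acyl-deactivated ring should keep C7 from ionising under these conditions.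

**Further compounds**
F1 | step 7 | 1-[2,4-dihydroxy-6-methoxy-3-[(1S)-1-[4-(TBSO)phenyl]prop-2-en-1-yl]phenyl]ethan-1-one | COc1cc(O)c([C@@H](C=C)c2ccc(O[Si](C)(C)C(C)(C)C)cc2)c(O)c1C(C)=O
F2 | step 7 | (3R)-1-[4-(TBSO)phenyl]hex-5-en-3-yl acetate | C=CC[C@H](OC(C)=O)CCc1ccc(O[Si](C)(C)C(C)(C)C)cc1
F3 | step 6 | 1-[2,4-dihydroxy-6-methoxy-3-[morpholin-4-yl[4-(TBSO)phenyl]methyl]phenyl]ethan-1-one (racemic) | COc1cc(O)c(C(N2CCOCC2)c2ccc(O[Si](C)(C)C(C)(C)C)cc2)c(O)c1C(C)=O
F4 | step 6 | 1-[3-[ethoxy[4-(TBSO)phenyl]methyl]-2,4-dihydroxy-6-methoxyphenyl]ethan-1-one (racemic) | CCOC(c1ccc(O[Si](C)(C)C(C)(C)C)cc1)c1c(O)cc(OC)c(C(C)=O)c1O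
F5 | step 8 | (3R,5E,7S)-7-[3-acetyl-2-hydroxy-4-methoxy-6-(methoxymethoxy)phenyl]-1,7-bis[4-(TBSO)phenyl]hept-5-en-3-yl acetate | COc1cc(OCOC)c([C@@H](/C=C/C[C@H](OC(C)=O)CCc2ccc(O[Si](C)(C)C(C)(C)C)cc2)c2ccc(O[Si](C)(C)C(C)(C)C)cc2)c(O)c1C(C)=O
F6 | step 8 | (E)-1-[2-hydroxy-3-[(1S,2E,5R)-5-hydroxy-1,7-bis(4-hydroxyphenyl)hept-2-en-1-yl]-6-methoxy-4-(methoxymethoxy)phenyl]-3-phenylprop-2-en-1-one | COc1cc(OCOC)c([C@@H](/C=C/C[C@H](O)CCc2ccc(O)cc2)c2ccc(O)cc2)c(O)c1C(=O)/C=C/c1ccccc1
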